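## Retrosynthetic overview

1. Target ⇐ Δ9 bicyclic anisoate: C10–OH and the Δ8 olefin come from epoxidation and selenoxide allylic transposition; the anisoate from acylation; C6–OH from a C4–OH-directed ketone reduction.
2. Key disconnection: C5–C1 and C7–C8 are cut together. An intramolecular oxyallyl-cation (4+3) cycloaddition of an acyclic chloromethyl ketone closes the cyclopentane and the cycloheptene in one operation and sets C5, C1 and C8 from C4.
3. Chloromethyl ketone ⇐ methyl ester + LiCH2Cl; (E,E)-diene ⇐ terminal alkyne by Zr-catalysed carboalumination and Negishi coupling.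
4. Alkyne ⇐ methyl ketone; hydroxy keto ester ⇐ ozonolysis of (S)-terpinen-4-ol, which supplies C1–C6, the isopropyl group and the C4 stereocentre.
5. Ring order: no ring until step 5, then the five- and seven-membered rings form simultaneously.

Assumption: (S)-(+)-terpinen-4-ol is bought in ≥98% ee (scalemic material would first be upgraded by the known enzymatic resolution).

Atom labels use daucane numbering: C1 = angular C–CH3, C4 = C(OH)iPr, C5 = ring-fusion CH, C6 = C–O, C8 = C–CH3, C10 = carbinol. β = face of the C1 methyl, α = the opposite face.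

## Route

Step 1
Reactants: 1 (S)-(+)-terpinen-4-ol
Product: 3 methyl (3S)-3-hydroxy-6-oxo-3-(propan-2-yl)heptanoate, via methoxy hydroperoxide 2 (not isolated)
Conditions: O3, NaHCO3, CH2Cl2/MeOH (5:1), −78 °C; then Ac2O, Et3N, 0 °C → rt
Reagents that add atoms: ozone ([O-][O+]=O); methanol (CO)
Why: Criegee ozonolysis under Schreiber's terminus-differentiating conditions – the carbonyl oxide forms on the CH terminus, is trapped by MeOH as α-methoxy hydroperoxide 2 and dehydrated by Ac2O/Et3N to the methyl ester while the methyl-bearing carbon becomes the ketone; the carbinol centre of 1 is carried through unchanged (no new stereocentre).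

Step 2
Reactants: 3 methyl (3S)-3-hydroxy-6-oxo-3-(propan-2-yl)heptanoate
Product: 5 methyl (3S)-3-hydroxy-3-(propan-2-yl)hept-6-ynoate, via vinyl triflate 4 (not isolated)
Conditions: LDA (2.1 equiv), THF, −78 °C; PhNTf2; then LDA (3.3 equiv), −78 → −40 °C; aq NH4Cl
Reagents that add atoms: none
Why: Kinetic (CH3-side) enolate O-triflation followed by E2 elimination of the 2-triflyloxy-1-alkene turns the methyl ketone into a terminal alkyne; the excess LDA holds the β-hydroxy ester as its alkoxide/ester-enolate dianion (Fráter–Seebach type), which neither eliminates nor retro-aldolises at −78 °C, and no stereocentre is formed.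

Step 3
Reactants: 5 methyl (3S)-3-hydroxy-3-(propan-2-yl)hept-6-ynoate; 6 (E)-1-bromoprop-1-ene
Product: 8 methyl (3S,6E,8E)-3-hydroxy-6-methyl-3-(propan-2-yl)deca-6,8-dienoate, via alkenylalane 7 (not isolated)
Conditions: AlMe3 (4 equiv), Cp2ZrCl2 (25 mol%), CH2Cl2, −20 → 0 °C; then 6, Pd(PPh3)4 (5 mol%), ZnCl2 (cat.), THF, rt
Reagents that add atoms: trimethylaluminium (C[Al](C)C); (E)-1-bromoprop-1-ene 6 (C/C=C/Br)
Why: Negishi Zr-catalysed carboalumination adds Me–Al syn across the terminal alkyne (Me to the internal carbon), which fixes the trisubstituted 6E geometry, and Pd-catalysed Negishi alkenyl–alkenyl coupling with retention on both partners gives the (6E,8E)-diene; no stereocentre is formed.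

Step 4
Reactants: 8 methyl (3S,6E,8E)-3-hydroxy-6-methyl-3-(propan-2-yl)deca-6,8-dienoate
Product: 10 (4S,7E,9E)-1-chloro-4-hydroxy-7-methyl-4-(propan-2-yl)undeca-7,9-dien-2-one, via lithium hemiketal 9 (not isolated)
Conditions: ICH2Cl, MeLi·LiBr (3 equiv each), THF, −78 °C; then AcOH, −78 °C → rt
Reagents that add atoms: chloroiodomethane (ClCI)
Why: Chloromethyllithium (from I/Li exchange, Barbier mode) adds once to the methyl ester because the tetrahedral lithium hemiketal 9 survives at −78 °C and collapses to the α-chloroketone only on acidic quench (ester → chloromethyl ketone homologation); the diene and the carbinol centre are untouched.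

Step 5
Reactants: 10 (4S,7E,9E)-1-chloro-4-hydroxy-7-methyl-4-(propan-2-yl)undeca-7,9-dien-2-one
Product: 12 (3R,3aR,6R,8aR)-3-hydroxy-6,8a-dimethyl-3-(propan-2-yl)-2,3,3a,5,6,8a-hexahydroazulen-4(1H)-one, via oxyallyl cation 11 (not isolated)
Conditions: Et3N (3 equiv), (CF3)2CHOH, 0.01 M (slow addition), 0 °C → rt
Reagents that add atoms: none
Why: Föhlisch/Harmata-type intramolecular oxyallyl-cation (4+3) cycloaddition – Et3N/HFIP ionises the enolised chloroketone to the W-shaped cation 11 (C4 syn to O–, C4–OH hydrogen-bonded in the oxyallyl plane, iPr on the face away from the diene), and the (E)-tethered diene adds through the extended transition state, closing C5–C1 and C7–C8 together so that C6 is cis to the C4–O bond, the ring fusion is trans (1β-CH3, 5α-H) and the two outside diene substituents end up cis (8α-CH3, 8β-H).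

Step 6
Reactants: 12 (3R,3aR,6R,8aR)-3-hydroxy-6,8a-dimethyl-3-(propan-2-yl)-2,3,3a,5,6,8a-hexahydroazulen-4(1H)-one
Product: 13 (3R,3aS,4S,6R,8aR)-6,8a-dimethyl-3-(propan-2-yl)-1,2,3,3a,4,5,6,8a-octahydroazulene-3,4-diol
Conditions: Me4NBH(OAc)3, MeCN/AcOH (1:1), −25 °C
Reagents that add atoms: none
Why: Evans–Saksena hydroxyl-directed reduction – the C4–O–B(OAc)2H species delivers hydride intramolecularly to the β-face of the C6 ketone, giving the 1,3-anti diol with the equatorial 6α-OH (an undirected hydride would come from the open α-face).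

Step 7
Reactants: 13 (3R,3aS,4S,6R,8aR)-6,8a-dimethyl-3-(propan-2-yl)-1,2,3,3a,4,5,6,8a-octahydroazulene-3,4-diol; 14 4-methoxybenzoyl chloride
Product: 15 (3R,3aS,4S,6R,8aR)-3-hydroxy-6,8a-dimethyl-3-(propan-2-yl)-1,2,3,3a,4,5,6,8a-octahydroazulen-4-yl 4-methoxybenzoate
Conditions: pyridine, DMAP (10 mol%), CH2Cl2, 0 °C → rt
Reagents that add atoms: 4-methoxybenzoyl chloride 14 (COc1ccc(C(Cl)=O)cc1)
Why: DMAP-catalysed acyl transfer (Einhorn/Steglich-type esterification) acylates only the secondary 6α-OH because the tertiary C4–OH is inert under these conditions; no stereocentre changes.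

Step 8
Reactants: 15 (3R,3aS,4S,6R,8aR)-3-hydroxy-6,8a-dimethyl-3-(propan-2-yl)-1,2,3,3a,4,5,6,8a-octahydroazulen-4-yl 4-methoxybenzoate
Product: 16 9α,10α-epoxide of 15 (oxirane on the face opposite the C1 methyl)
Conditions: mCPBA, NaHCO3, CH2Cl2, 0 °C
Reagents that add atoms: 3-chloroperoxybenzoic acid (OOC(=O)c1cccc(Cl)c1)
Why: Prilezhaev epoxidation of the only olefin; the peracid attacks the α-face because the pseudo-axial angular C1 methyl on the adjacent carbon blocks the β-face, which sets the C10–O bond α.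

Step 9
Reactants: 16 9α,10α-epoxide of 15
Product: 19 (3R,3aS,4S,8R,8aS)-3,8-dihydroxy-6,8a-dimethyl-3-(propan-2-yl)-1,2,3,3a,4,5,8,8a-octahydroazulen-4-yl 4-methoxybenzoate, via hydroxy selenide 17 (not isolated), via selenoxide 18 (not isolated)
Conditions: (PhSe)2, NaBH4, EtOH, 60 °C; then THF, 30% H2O2, 0 °C → rt
Reagents that add atoms: none
Why: Sharpless–Lauer epoxide-to-allylic-alcohol transposition – PhSe– opens the epoxide by trans-diaxial SN2 attack at C9 (C10 is neopentyl) so the 10α C–O bond is kept, and the selenoxide undergoes syn-elimination through the cis 8β-H, away from the carbinol carbon, to give the Δ8 olefin.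

## Compound list

1 | (S)-(+)-terpinen-4-ol, (1S)-4-methyl-1-(propan-2-yl)cyclohex-3-en-1-ol | CC1=CC[C@](O)(C(C)C)CC1 | starting material
2 | (5S)-5-hydroxy-7-hydroperoxy-7-methoxy-5-(propan-2-yl)heptan-2-one (both C7 epimers) | COC(OO)C[C@](O)(C(C)C)CCC(C)=O | intermediate
3 | methyl (3S)-3-hydroxy-6-oxo-3-(propan-2-yl)heptanoate | COC(=O)C[C@](O)(C(C)C)CCC(C)=O | intermediate
4 | methyl (3S)-3-hydroxy-3-(propan-2-yl)-6-[(trifluoromethanesulfonyl)oxy]hept-6-enoate | COC(=O)C[C@](O)(C(C)C)CCC(=C)OS(=O)(=O)C(F)(F)F | intermediate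
5 | methyl (3S)-3-hydroxy-3-(propan-2-yl)hept-6-ynoate | COC(=O)C[C@](O)(C(C)C)CCC#C | intermediate
6 | (E)-1-bromoprop-1-ene | C/C=C/Br | starting material
7 | methyl (3S,6E)-7-(dimethylalumanyl)-3-[(dimethylalumanyl)oxy]-6-methyl-3-(propan-2-yl)hept-6-enoate | COC(=O)C[C@](O[Al](C)C)(C(C)C)CC/C(C)=C/[Al](C)C | intermediate
8 | methyl (3S,6E,8E)-3-hydroxy-6-methyl-3-(propan-2-yl)deca-6,8-dienoate | COC(=O)C[C@](O)(C(C)C)CC/C(C)=C/C=C/C | intermediate
9 | dilithium (4S,7E,9E)-1-chloro-2-methoxy-7-methyl-4-(propan-2-yl)undeca-7,9-diene-2,4-diolate (C2 undefined) | [Li+].[Li+].COC([O-])(CCl)C[C@]([O-])(C(C)C)CC/C(C)=C/C=C/C | intermediate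
10 | (4S,7E,9E)-1-chloro-4-hydroxy-7-methyl-4-(propan-2-yl)undeca-7,9-dien-2-one | ClCC(=O)C[C@](O)(C(C)C)CC/C(C)=C/C=C/C | intermediate
11 | W-configured 2-oxidoallyl cation from 10 (C4 syn to O–) | [CH2+]/C([O-])=C/[C@](O)(C(C)C)CC/C(C)=C/C=C/C | intermediate
12 | (3R,3aR,6R,8aR)-3-hydroxy-6,8a-dimethyl-3-(propan-2-yl)-2,3,3a,5,6,8a-hexahydroazulen-4(1H)-one (4β-OH, 5α-H, 1β-CH3, 8α-CH3, Δ9, C6 ketone) | O=C2C[C@@H](C)C=C[C@@]3(C)CC[C@@](O)(C(C)C)[C@H]23 | intermediate
13 | (3R,3aS,4S,6R,8aR)-6,8a-dimethyl-3-(propan-2-yl)-1,2,3,3a,4,5,6,8a-octahydroazulene-3,4-diol (4β-OH, 6α-OH) | O[C@H]2C[C@@H](C)C=C[C@@]3(C)CC[C@@](O)(C(C)C)[C@H]23 | intermediate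
14 | 4-methoxybenzoyl chloride | COc1ccc(C(Cl)=O)cc1 | starting material
15 | (3R,3aS,4S,6R,8aR)-3-hydroxy-6,8a-dimethyl-3-(propan-2-yl)-1,2,3,3a,4,5,6,8a-octahydroazulen-4-yl 4-methoxybenzoate | COc1ccc(C(=O)O[C@H]2C[C@@H](C)C=C[C@@]3(C)CC[C@@](O)(C(C)C)[C@H]23)cc1 | intermediate
16 | 9α,10α-epoxide of 15 (4β-OH, 6α-anisoyloxy, 8α-CH3) | COc1ccc(C(=O)O[C@H]2C[C@@H](C)[C@H]4O[C@H]4[C@@]3(C)CC[C@@](O)(C(C)C)[C@H]23)cc1 | intermediate
17 | 9β-(phenylselanyl)-10α-hydroxy compound from 16 (4β,10α-diol, 6α-anisoate, 8α-CH3, 8β-H) | COc1ccc(C(=O)O[C@H]2C[C@@H](C)[C@H]([Se]c4ccccc4)[C@@H](O)[C@@]3(C)CC[C@@](O)(C(C)C)[C@H]23)cc1 | intermediate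
18 | Se-oxide of 17 (selenium configuration undefined) | COc1ccc(C(=O)O[C@H]2C[C@@H](C)[C@H]([Se](=O)c4ccccc4)[C@@H](O)[C@@]3(C)CC[C@@](O)(C(C)C)[C@H]23)cc1 | intermediate
19 | CNP0211568.1, (3R,3aS,4S,8R,8aS)-3,8-dihydroxy-6,8a-dimethyl-3-(propan-2-yl)-1,2,3,3a,4,5,8,8a-octahydroazulen-4-yl 4-methoxybenzoate | COc1ccc(C(=O)O[C@H]2CC(C)=C[C@@H](O)[C@@]3(C)CC[C@@](O)(C(C)C)[C@H]23)cc1 | target

## Step count and risks

Total step count: 9. Longest linear sequence: 9 steps (1 → 19).

The three steps most likely to fail, each with one fallback: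

First, the (4+3) cycloaddition that makes 12.
- Failure modes: the free tertiary hydroxyl may capture the chloroketone or the cation (3(2H)-furanone formation); the diene terminus that becomes C1 carries an inside methyl and may react too slowly, so that Favorskii or solvent-capture products win; and the facial or extended/compact selectivity that fixes C1 relative to C4 may be lower than predicted.
- Fallback: it sets out from 10 and masks the hydroxyl, replacing hydrogen-bond control by allylic-strain control. TESOTf/2,6-lutidine (CH2Cl2, −78 °C) gives (4S,7E,9E)-1-chloro-7-methyl-4-(propan-2-yl)-4-[(triethylsilyl)oxy]undeca-7,9-dien-2-one F1. The cation is then generated in Föhlisch's lithium-salt medium (3 M LiClO4 in Et2O, Et3N, rt), where the silyloxy oxygen is the smallest C4 substituent and lies in the oxyallyl plane; this gives the 4-O-triethylsilyl ether of 12 F2. HF·pyridine in THF removes the silyl group and the fallback comes back to the route at 12.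

Second, the one-pot conversion of the methyl ketone of 3 into the alkyne 5.
- Failure modes: imperfect CH3-versus-CH2 enolisation, triflation of the alkoxide, or degradation of the β-hydroxy ester by the amide base.
- Fallback: it sets out from 3 and replaces the alkyne/carbometalation logic by direct carbonyl olefination. Wittig reaction with the ylide from (E)-but-2-en-1-yl(triphenyl)phosphonium bromide (n-BuLi, THF, −78 → 25 °C) gives 8 in one step, skipping 5 and 7. The cost is stereocontrol: it forms 8 together with methyl (3S,6Z,8E)-3-hydroxy-6-methyl-3-(propan-2-yl)deca-6,8-dienoate F3, which is removed on AgNO3-impregnated silica. The fallback comes back to the route at 8.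

Third, the epoxide opening and selenoxide elimination that end the route.
- Failure modes: it needs SN2 attack next to a branched carbon, survival of the anisoate towards the selenolate, and the 8β-H predicted from the cycloaddition.
- Fallback: it sets out from 16 and uses a radical mechanism with no syn/anti requirement at C8. Cp2TiCl (from Cp2TiCl2 and Mn dust, THF, rt) opens the epoxide homolytically to the C9 radical/C10 titanium alkoxide; a second Ti(III) traps the radical and β-hydride loss from the tertiary C8–H gives the Δ8 allylic alcohol directly. Regioselectivity of the homolysis is the weak point. It comes back to the route at 19 and makes no new compound (F0).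

Further compounds
F1 | step 5 | (4S,7E,9E)-1-chloro-7-methyl-4-(propan-2-yl)-4-[(triethylsilyl)oxy]undeca-7,9-dien-2-one | ClCC(=O)C[C@](O[Si](CC)(CC)CC)(C(C)C)CC/C(C)=C/C=C/C
F2 | step 5 | 4-O-triethylsilyl ether of 12 | O=C2C[C@@H](C)C=C[C@@]3(C)CC[C@@](O[Si](CC)(CC)CC)(C(C)C)[C@H]23
F3 | step 2 | methyl (3S,6Z,8E)-3-hydroxy-6-methyl-3-(propan-2-yl)deca-6,8-dienoate | COC(=O)C[C@](O)(C(C)C)CC/C(C)=C\C=C\C
F0 | step 9 | none | none
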